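The target is traced back to its hexadecamethyl ether lacking three oxygens: the one on C5 of the central ring B and the one on C4 of each terminal biaryl ring E. In that precursor B5–H, E4–H and E4'–H are the only aryl C–H bonds with two C–H neighbours; B4/B6 and E3/E5 have one ortho oxygen, and every C–H of rings A, C and D lies between two oxygens. A single iridium-catalysed borylation/oxidation therefore makes all three C–O bonds. The precursor comes from a Suzuki-derived ring D–E phenol, a ring C aldehyde used as a masked phenol, and a twofold Ullmann coupling onto a ring A–B dibromide; BBr3 then frees nineteen hydroxyls.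

Key step: step 8

Ring letters: A = terminal 3,5-dioxygenated phenoxy ring; B = central ring (B2 carries O–A, B1 and B3 carry O–C and O–C'); C, C' = rings bound to B through the oxygen on C1, with oxygens on C2 and C6 and O–D on C4; D, D' = rings with D1–O–C, oxygens on D2, D4, D6 and ring E on D5; E, E' = terminal rings bound through E1.

Remark on the chemistry: the selectivity is argued from the C–H bonds of precursor 15, not from the hydroxylated carbons of the target, because in the target the oxygen-bearing carbons of ring A and C4 of rings C/C' also have two C–H neighbours. In 15 the six C–H bonds at B4, B6, E3, E5, E3' and E5' have one ortho oxygen, not two, and are the real competitors.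

Assumptions: the target has no stereocentre and no stereogenic axis, since ring E is symmetric about the biaryl bond. Compounds 7 and 12 are taken as catalogue compounds.

Step 1
Reactants: 1 2,4,6-trimethoxybenzaldehyde
Product: 2 3-bromo-2,4,6-trimethoxybenzaldehyde
Conditions: NBS (1.0 equiv), MeCN, 0 °C to rt, dark
Reagents that add atoms: N-bromosuccinimide, O=C1CCC(=O)N1Br
Why: Electrophilic aromatic bromination: the two free ring positions of 1 are equivalent and each is activated by two flanking methoxy groups, while the formyl group tempers the ring enough that one equivalent of NBS should stop at the monobromide.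

Step 2
Reactants: 2 3-bromo-2,4,6-trimethoxybenzaldehyde; 3 2,6-dimethoxyphenylboronic acid (2 equiv)
Product: 4 2,2',4,6,6'-pentamethoxybiphenyl-3-carbaldehyde
Conditions: Pd(OAc)2 (5 mol %), SPhos (10 mol %), K3PO4, toluene/H2O 10:1, 100 °C
Reagents that add atoms: none
Why: Suzuki–Miyaura coupling: zerovalent palladium carrying the bulky, electron-rich SPhos ligand is established for tetra-ortho-substituted biaryls, and an excess of 3 offsets its protodeboronation.

Step 3
Reactants: 4 2,2',4,6,6'-pentamethoxybiphenyl-3-carbaldehyde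
Product: 6 2,2',4,6,6'-pentamethoxybiphenyl-3-ol, via aryl formate 5 (not isolated)
Conditions: mCPBA, CH2Cl2, 0 °C to rt; then K2CO3 (cat.), MeOH, rt
Reagents that add atoms: 3-chloroperoxybenzoic acid (mCPBA), O=C(OO)c1cccc(Cl)c1
Why: Baeyer–Villiger (Dakin-type) oxidation: in the Criegee adduct the electron-rich aryl group with two ortho methoxy groups migrates in preference to hydride, and mild methanolysis of formate 5 should release the phenol without touching the methyl ethers.

Step 4
Reactants: 6 2,2',4,6,6'-pentamethoxybiphenyl-3-ol; 7 4-bromo-2,6-dimethoxybenzaldehyde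
Product: 8 2,6-dimethoxy-4-[(2,2',4,6,6'-pentamethoxybiphenyl-3-yl)oxy]benzaldehyde
Conditions: CuI (10 mol %), picolinic acid (20 mol %), K3PO4, DMSO, 90 °C
Reagents that add atoms: none
Why: Ullmann-type diaryl ether synthesis: the picolinate-ligated CuI catalyst is known to arylate 2,6-disubstituted phenols, and the bromide of 7 is unhindered and activated by the para formyl group, so the hindered phenoxide of 6 should couple cleanly.

Step 5
Reactants: 8 2,6-dimethoxy-4-[(2,2',4,6,6'-pentamethoxybiphenyl-3-yl)oxy]benzaldehyde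
Product: 10 2,6-dimethoxy-4-[(2,2',4,6,6'-pentamethoxybiphenyl-3-yl)oxy]phenol, via aryl formate 9 (not isolated)
Conditions: mCPBA, CH2Cl2, 0 °C; then K2CO3 (cat.), MeOH, rt
Reagents that add atoms: 3-chloroperoxybenzoic acid (mCPBA), O=C(OO)c1cccc(Cl)c1
Why: Baeyer–Villiger (Dakin-type) oxidation as in step 3: the 2,6-dimethoxy-4-aryloxyphenyl group migrates readily, and the phenol stays masked as formate 9 until the excess peracid has been washed out, which should protect the electron-rich product from over-oxidation.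

Step 6
Reactants: 11 2,6-dibromophenol; 12 3,5-dimethoxyphenylboronic acid (2 equiv)
Product: 13 1,3-dibromo-2-(3,5-dimethoxyphenoxy)benzene
Conditions: Cu(OAc)2 (2 equiv), pyridine, 4 Å MS, CH2Cl2, rt
Reagents that add atoms: none
Why: Chan–Lam coupling: aryl transfer from boron to divalent copper and C–O reductive elimination from the trivalent copper aryl phenoxide proceed at room temperature, where 2,6-dihalophenols are known to couple and the C–Br bonds are left intact.

Step 7
Reactants: 13 1,3-dibromo-2-(3,5-dimethoxyphenoxy)benzene; 10 2,6-dimethoxy-4-[(2,2',4,6,6'-pentamethoxybiphenyl-3-yl)oxy]phenol (2.4 equiv)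
Product: 15 2-(3,5-dimethoxyphenoxy)-1,3-bis{2,6-dimethoxy-4-[(2,2',4,6,6'-pentamethoxybiphenyl-3-yl)oxy]phenoxy}benzene (hexadecamethyl ether lacking the oxygens at B5, E4 and E4'), via monoether bromide 14 (not isolated)
Conditions: CuI (40 mol %), picolinic acid (80 mol %), K3PO4, DMSO, 110 °C
Reagents that add atoms: none
Why: Twofold Ullmann-type diaryl ether synthesis: the CuI/picolinic acid system tolerates ortho-substituted aryl halides together with 2,6-disubstituted phenols, and the excess of 10 should drive monoether bromide 14 on to the 1,2,3-triaryloxybenzene.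

Step 8
Reactants: 15 hexadecamethyl ether lacking the oxygens at B5, E4 and E4'
Product: 17 4-(3,5-dimethoxyphenoxy)-3,5-bis{4-[(4'-hydroxy-2,2',4,6,6'-pentamethoxybiphenyl-3-yl)oxy]-2,6-dimethoxyphenoxy}phenol (hexadecamethyl ether with free hydroxyls at B5, E4 and E4'), via tris(pinacolboronate) 16 (not isolated)
Conditions: [Ir(OMe)(cod)]2 (5 mol %), 4,4'-di-tert-butyl-2,2'-bipyridine (10 mol %), B2pin2 (4.5 equiv), THF, 80 °C; then 30% H2O2, aq NaOH, THF, 0 °C to rt
Reagents that add atoms: hydrogen peroxide, OO (oxygen of the three new hydroxyls); bis(pinacolato)diboron, CC1(C)OB(OC1(C)C)B1OC(C)(C)C(C)(C)O1, supplies the boryl groups of 16, which do not remain in 17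
Why: The trivalent iridium tris(boryl) complex (dtbpy)Ir(Bpin)3 cleaves an aryl C–H bond by oxidative addition, C–B reductive elimination releases the arylboronate and B2pin2 regenerates the tris(boryl); hydroperoxide then adds to boron and the aryl group shifts from boron to oxygen, so each hydroxyl appears exactly where boron was. The closest known reaction type is the sterically governed iridium-catalysed C–H borylation of 1,3-di- and 1,2,3-trisubstituted alkoxyarenes at the mutually meta position, run in one pot with oxidation of the boronate to the phenol. No ring is closed and no stereocentre is created; three C–O bonds are formed. Site selectivity among eighteen aryl C–H bonds is required: the crowded iridium centre does not engage the nine C–H bonds of rings A, C/C' and D/D', which all lie between two oxygens, and reacts only slowly at the six with one ortho oxygen (B4, B6, E3, E5, E3', E5'), leaving B5–H, E4–H and E4'–H, the only ones with two C–H neighbours. Each borylation also converts its two neighbouring C–H bonds into doubly flanked ones, so excess B2pin2 can force threefold conversion without over-borylation. Methyl and diaryl ethers are inert to both stages, and 15 carries no O–H, halide or carbonyl group that could divert the catalyst.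

Step 9
Reactants: 17 hexadecamethyl ether with free hydroxyls at B5, E4 and E4'
Product: 18 4-(3,5-dihydroxyphenoxy)-3,5-bis{4-[(2,2',4,4',6,6'-hexahydroxybiphenyl-3-yl)oxy]-2,6-dihydroxyphenoxy}phenol (CNP0227063.0)
Conditions: BBr3 (40 equiv), CH2Cl2, −78 °C to rt, argon; then H2O, 0 °C
Reagents that add atoms: none
Why: Lewis acid-mediated aryl methyl ether cleavage: BBr3 coordinates each methoxy oxygen and bromide removes the methyl group by SN2 attack, while the diaryl ether and biaryl bonds offer no sp3 carbon and are inert, so hydrolysis of the aryl borates should release all nineteen hydroxyls.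

Compound list
1 | 2,4,6-trimethoxybenzaldehyde | COc1cc(OC)c(C=O)c(OC)c1 | starting material
2 | 3-bromo-2,4,6-trimethoxybenzaldehyde | COc1cc(OC)c(C=O)c(OC)c1Br | intermediate
3 | 2,6-dimethoxyphenylboronic acid | COc1cccc(OC)c1B(O)O | starting material
4 | 2,2',4,6,6'-pentamethoxybiphenyl-3-carbaldehyde | COc1cc(OC)c(C=O)c(OC)c1-c1c(OC)cccc1OC | intermediate
5 | 2,2',4,6,6'-pentamethoxybiphenyl-3-yl formate (not isolated) | COc1cc(OC)c(OC=O)c(OC)c1-c1c(OC)cccc1OC | intermediate
6 | 2,2',4,6,6'-pentamethoxybiphenyl-3-ol | COc1cc(OC)c(O)c(OC)c1-c1c(OC)cccc1OC | intermediate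
7 | 4-bromo-2,6-dimethoxybenzaldehyde | COc1cc(Br)cc(OC)c1C=O | starting material
8 | 2,6-dimethoxy-4-[(2,2',4,6,6'-pentamethoxybiphenyl-3-yl)oxy]benzaldehyde | COc1cc(Oc2c(OC)cc(OC)c(-c3c(OC)cccc3OC)c2OC)cc(OC)c1C=O | intermediate
9 | 2,6-dimethoxy-4-[(2,2',4,6,6'-pentamethoxybiphenyl-3-yl)oxy]phenyl formate (not isolated) | COc1cc(Oc2c(OC)cc(OC)c(-c3c(OC)cccc3OC)c2OC)cc(OC)c1OC=O | intermediate
10 | 2,6-dimethoxy-4-[(2,2',4,6,6'-pentamethoxybiphenyl-3-yl)oxy]phenol | COc1cc(Oc2c(OC)cc(OC)c(-c3c(OC)cccc3OC)c2OC)cc(OC)c1O | intermediate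
11 | 2,6-dibromophenol | Oc1c(Br)cccc1Br | starting material
12 | 3,5-dimethoxyphenylboronic acid | COc1cc(OC)cc(B(O)O)c1 | starting material
13 | 1,3-dibromo-2-(3,5-dimethoxyphenoxy)benzene | COc1cc(OC)cc(Oc2c(Br)cccc2Br)c1 | intermediate
14 | 1-bromo-2-(3,5-dimethoxyphenoxy)-3-{2,6-dimethoxy-4-[(2,2',4,6,6'-pentamethoxybiphenyl-3-yl)oxy]phenoxy}benzene (not isolated) | COc1cc(OC)cc(Oc2c(Br)cccc2Oc2c(OC)cc(Oc3c(OC)cc(OC)c(-c4c(OC)cccc4OC)c3OC)cc2OC)c1 | intermediate
15 | 2-(3,5-dimethoxyphenoxy)-1,3-bis{2,6-dimethoxy-4-[(2,2',4,6,6'-pentamethoxybiphenyl-3-yl)oxy]phenoxy}benzene | COc1cc(OC)cc(Oc2c(Oc3c(OC)cc(Oc4c(OC)cc(OC)c(-c5c(OC)cccc5OC)c4OC)cc3OC)cccc2Oc2c(OC)cc(Oc3c(OC)cc(OC)c(-c4c(OC)cccc4OC)c3OC)cc2OC)c1 | intermediate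
16 | tris(4,4,5,5-tetramethyl-1,3,2-dioxaborolan-2-yl) derivative of 15 at B5, E4 and E4' (not isolated) | COc1cc(OC)cc(Oc2c(Oc3c(OC)cc(Oc4c(OC)cc(OC)c(-c5c(OC)cc(B6OC(C)(C)C(C)(C)O6)cc5OC)c4OC)cc3OC)cc(B3OC(C)(C)C(C)(C)O3)cc2Oc2c(OC)cc(Oc3c(OC)cc(OC)c(-c4c(OC)cc(B5OC(C)(C)C(C)(C)O5)cc4OC)c3OC)cc2OC)c1 | intermediate
17 | 4-(3,5-dimethoxyphenoxy)-3,5-bis{4-[(4'-hydroxy-2,2',4,6,6'-pentamethoxybiphenyl-3-yl)oxy]-2,6-dimethoxyphenoxy}phenol | COc1cc(OC)cc(Oc2c(Oc3c(OC)cc(Oc4c(OC)cc(OC)c(-c5c(OC)cc(O)cc5OC)c4OC)cc3OC)cc(O)cc2Oc2c(OC)cc(Oc3c(OC)cc(OC)c(-c4c(OC)cc(O)cc4OC)c3OC)cc2OC)c1 | intermediate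
18 | 4-(3,5-dihydroxyphenoxy)-3,5-bis{4-[(2,2',4,4',6,6'-hexahydroxybiphenyl-3-yl)oxy]-2,6-dihydroxyphenoxy}phenol (CNP0227063.0) | Oc1cc(O)cc(Oc2c(Oc3c(O)cc(Oc4c(O)cc(O)c(-c5c(O)cc(O)cc5O)c4O)cc3O)cc(O)cc2Oc2c(O)cc(Oc3c(O)cc(O)c(-c4c(O)cc(O)cc4O)c3O)cc2O)c1 | target

Total step count: 9. Longest linear sequence: 8 steps (steps 1, 2, 3, 4, 5, 7, 8, 9); step 6 is a one-step side branch.

Steps most likely to fail

Step 7 (twofold Ullmann etherification). The second C–O coupling must occur at a bromide wedged beside two aryloxy groups with a 2,6-dimethoxyphenoxide as nucleophile. The reaction may stall at the monoether stage, or the C–Br bond may be reduced before the hindered phenoxide is transferred. The fallback forms both B–O–C bonds by nucleophilic aromatic substitution on an ortho-activated ring B and attaches ring A last. It sets out from 10: two equivalents with 2,6-difluorobenzaldehyde (K2CO3, DMF, 110 °C) would give, through the 2-fluoro-6-aryloxybenzaldehyde F1, the 2,6-bis(aryloxy)benzaldehyde F2. Baeyer–Villiger oxidation with mCPBA to the aryl formate F3 and methanolysis would give the 2,6-bis(aryloxy)phenol F4. Chan–Lam coupling of F4 with 12 (Cu(OAc)2, pyridine, CH2Cl2, rt) would come back to the route at 15.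

Step 8 (threefold borylation/oxidation). Borylation of a large, electron-rich substrate may stop before all three sites have reacted, or leak to the six C–H bonds with a single ortho oxygen, giving mixtures of partly or wrongly oxygenated ethers that are hard to separate. The fallback gives up late oxygenation and carries the three oxygens as methyl ethers from the building blocks. It sets out from 2: Suzuki–Miyaura coupling with 2,4,6-trimethoxyphenylboronic acid (Pd(OAc)2, SPhos, K3PO4) would give the hexamethoxybiphenyl aldehyde F5, mCPBA its formate F6, and methanolysis the hexamethoxybiphenylol F7. Ullmann coupling of F7 with 7 would give the arm aldehyde F8, and a second Dakin sequence, through the arm formate F9, the arm phenol F10. In parallel, Chan–Lam coupling of 2,6-dibromo-4-methoxyphenol with 12 would give the methoxy dibromide F11. Twofold Ullmann coupling of F11 with F10, through the monoether bromide F12, would give the nonadecamethyl ether F13, which BBr3 would convert directly into 18, where the fallback comes back to the route.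

Step 2 (tetra-ortho-substituted Suzuki–Miyaura coupling). Protodeboronation of 3 under hot basic conditions may outrun the slow transmetalation onto the doubly flanked arylpalladium bromide, so that 2 is left unconsumed. The fallback is a Negishi coupling with an arylzinc reagent made by directed lithiation, which transmetalates under neutral, anhydrous conditions and tolerates the aldehyde. It sets out from 2: 1,3-dimethoxybenzene would be lithiated between its methoxy groups (n-BuLi, THF, 0 °C) to 2,6-dimethoxyphenyllithium F14 and transmetalated with ZnCl2 to 2,6-dimethoxyphenylzinc chloride F15. Cross-coupling of F15 with 2 (Pd2(dba)3, RuPhos, THF, 65 °C) would come back to the route at 4.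

Further compounds
F1 | step 7 | 2-fluoro-6-{2,6-dimethoxy-4-[(2,2',4,6,6'-pentamethoxybiphenyl-3-yl)oxy]phenoxy}benzaldehyde | O=Cc1c(F)cccc1Oc1c(OC)cc(Oc2c(OC)cc(OC)c(-c3c(OC)cccc3OC)c2OC)cc1OC
F2 | step 7 | 2,6-bis{2,6-dimethoxy-4-[(2,2',4,6,6'-pentamethoxybiphenyl-3-yl)oxy]phenoxy}benzaldehyde | O=Cc1c(Oc2c(OC)cc(Oc3c(OC)cc(OC)c(-c4c(OC)cccc4OC)c3OC)cc2OC)cccc1Oc1c(OC)cc(Oc2c(OC)cc(OC)c(-c3c(OC)cccc3OC)c2OC)cc1OC
F3 | step 7 | 2,6-bis{2,6-dimethoxy-4-[(2,2',4,6,6'-pentamethoxybiphenyl-3-yl)oxy]phenoxy}phenyl formate | O=COc1c(Oc2c(OC)cc(Oc3c(OC)cc(OC)c(-c4c(OC)cccc4OC)c3OC)cc2OC)cccc1Oc1c(OC)cc(Oc2c(OC)cc(OC)c(-c3c(OC)cccc3OC)c2OC)cc1OC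
F4 | step 7 | 2,6-bis{2,6-dimethoxy-4-[(2,2',4,6,6'-pentamethoxybiphenyl-3-yl)oxy]phenoxy}phenol | Oc1c(Oc2c(OC)cc(Oc3c(OC)cc(OC)c(-c4c(OC)cccc4OC)c3OC)cc2OC)cccc1Oc1c(OC)cc(Oc2c(OC)cc(OC)c(-c3c(OC)cccc3OC)c2OC)cc1OC
F5 | step 8 | 2,2',4,4',6,6'-hexamethoxybiphenyl-3-carbaldehyde | COc1cc(OC)c(C=O)c(OC)c1-c1c(OC)cc(OC)cc1OC
F6 | step 8 | 2,2',4,4',6,6'-hexamethoxybiphenyl-3-yl formate | COc1cc(OC)c(OC=O)c(OC)c1-c1c(OC)cc(OC)cc1OC
F7 | step 8 | 2,2',4,4',6,6'-hexamethoxybiphenyl-3-ol | COc1cc(OC)c(O)c(OC)c1-c1c(OC)cc(OC)cc1OC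
F8 | step 8 | 4-[(2,2',4,4',6,6'-hexamethoxybiphenyl-3-yl)oxy]-2,6-dimethoxybenzaldehyde | COc1cc(Oc2c(OC)cc(OC)c(-c3c(OC)cc(OC)cc3OC)c2OC)cc(OC)c1C=O
F9 | step 8 | 4-[(2,2',4,4',6,6'-hexamethoxybiphenyl-3-yl)oxy]-2,6-dimethoxyphenyl formate | COc1cc(Oc2c(OC)cc(OC)c(-c3c(OC)cc(OC)cc3OC)c2OC)cc(OC)c1OC=O
F10 | step 8 | 4-[(2,2',4,4',6,6'-hexamethoxybiphenyl-3-yl)oxy]-2,6-dimethoxyphenol | COc1cc(Oc2c(OC)cc(OC)c(-c3c(OC)cc(OC)cc3OC)c2OC)cc(OC)c1O
F11 | step 8 | 1,3-dibromo-2-(3,5-dimethoxyphenoxy)-5-methoxybenzene | COc1cc(OC)cc(Oc2c(Br)cc(OC)cc2Br)c1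
F12 | step 8 | 1-bromo-2-(3,5-dimethoxyphenoxy)-3-{4-[(2,2',4,4',6,6'-hexamethoxybiphenyl-3-yl)oxy]-2,6-dimethoxyphenoxy}-5-methoxybenzene | COc1cc(OC)cc(Oc2c(Br)cc(OC)cc2Oc2c(OC)cc(Oc3c(OC)cc(OC)c(-c4c(OC)cc(OC)cc4OC)c3OC)cc2OC)c1
F13 | step 8 | 2-(3,5-dimethoxyphenoxy)-1,3-bis{4-[(2,2',4,4',6,6'-hexamethoxybiphenyl-3-yl)oxy]-2,6-dimethoxyphenoxy}-5-methoxybenzene (nonadecamethyl ether of 18) | COc1cc(OC)cc(Oc2c(Oc3c(OC)cc(Oc4c(OC)cc(OC)c(-c5c(OC)cc(OC)cc5OC)c4OC)cc3OC)cc(OC)cc2Oc2c(OC)cc(Oc3c(OC)cc(OC)c(-c4c(OC)cc(OC)cc4OC)c3OC)cc2OC)c1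
F14 | step 2 | 2,6-dimethoxyphenyllithium | [Li]c1c(OC)cccc1OC
F15 | step 2 | 2,6-dimethoxyphenylzinc chloride | Cl[Zn]c1c(OC)cccc1OC
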